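At 5.0 h the flask is read, and the reading tells what the catalyst turnovers have left of left-handed substrate (L) and right-handed substrate (R).

| flask | left-handed substrate | right-handed substrate | solid reagent | precatalyst | remark | time |
|---|---|---|---|---|---|---|
| delta | 0.25 M | 0.25 M | 0.75 M | 0.060 mM | run made earlier |  |
| beta | 0.25 M | 0.25 M | 0.75 M | 0.090 mM | run made earlier |  |
| alpha | 0.12 M | 0.12 M | 0.75 M | 0.12 mM | run made earlier |  |
| flask | 0.25 M | 0.25 M | 0.750 M | 0.12 mM |  | 5.0 h |

| run | time / h | left-handed substrate / % | right-handed substrate / % |
|---|---|---|---|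
| delta | 0.500 | 48.8 | 50.5 |
| delta | 1.50 | 43.5 | 50.1 |
| delta | 3.00 | 36.0 | 50.0 |
| delta | 4.00 | 30.8 | 50.3 |
| delta | 6.00 | 21.2 | 48.8 |
| beta | 1.33 | 43.2 | 49.6 |
| beta | 2.50 | 36.7 | 49.2 |
| beta | 4.00 | 28.0 | 49.5 |
| beta | 5.00 | 21.3 | 50.1 |
| beta | 6.00 | 16.7 | 49.6 |
| alpha | 1.33 | 36.1 | 49.9 |
| alpha | 2.50 | 20.5 | 49.0 |
| alpha | 4.00 | 6.4 | 48.9 |
| alpha | 5.00 | 0.9 | 47.5 |
| alpha | 6.00 | 0.4 | 46.7 |

(readings scatter by 0.5 percentage points)

- part of the left-handed substrate and right-handed substrate charged together that has reacted at 5.0 h
- excess of left-handed product over right-handed product in the product at 5.0 h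
- excess of right-handed substrate over left-handed substrate among what is left of the two at 5.0 h

- free catalyst is single-handed; left-handed substrate and right-handed substrate are mirror images of each other, charged as a racemate, each of them at the stated concentration
- solid, in amounts per volume of the solution: solid reagent
- at the start none of the solid reagent is in solution
- an excess is the difference of the two amounts in percent of their sum
- an excess is below zero if the other one leads

Follow one turnover to its fork. It is taken here to choose L over R with odds s·[L]/[R], so the fractions left of their charges, x_L and x_R, obey x_R = x_L^(1/s). The alpha run at 4.00 h gives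

s = ln x_L / ln x_R = 92.4

This s is the selectivity factor, how many times more readily a molecule of L reacts than one of R at equal concentration. It is rough, since R has lost 1.1 percentage points against a scatter of 0.5 points.

Two extreme versions of the flask can be reckoned for L at 5.0 h. If precatalyst beyond the beta charge added nothing, the flask would repeat the beta run, with L read at 21.3 %, having lost 28.7 %. If the loss of L grew in proportion to precatalyst, L would stand at 11.7 %.

From delta to beta, precatalyst rose 1.50 times, but the loss of L at 6.00 h rose less than that, 1.16 times. Read off these two scattered readings, that is an order of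

n = 0.358

Assumed to hold also at 5.0 h and carried from beta to the flask, this gives

L = 18.2 %, R = 49.5 %

so my own reckoning is c = 32.3 %, eP = 96.9 % and eS = 46.2 %.

The forecast, which differs from these figures and holds that “Selectivity from alpha's late right-handed loss is about 70”, gives 33.2 %, 95.5 % and 47.6 %.

The flask gives 30.5 %, 97.2 % and 42.7 %.

    coupling partner + precatalyst → free catalyst + spent reagent (k = 0.110 M⁻¹ s⁻¹)
    coupling partner + catalyst intermediate B → free catalyst + right-handed product (k = 0.440 M⁻¹ s⁻¹)
    coupling partner + catalyst intermediate A → free catalyst + left-handed product (k = 19.0 M⁻¹ s⁻¹)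
    free catalyst + right-handed substrate ⇌ catalyst intermediate B (K = 24.0 M⁻¹, k = 330 M⁻¹ s⁻¹)
    solid reagent ⇌ coupling partner, rate k5*(cs5 - [coupling partner]) while solid is left; crystals form when [coupling partner] > cs5 (solubility = 28.0 mM, k = 4.20 × 10⁻⁴ s⁻¹)
    free catalyst + left-handed substrate ⇌ catalyst intermediate A (K = 60.0 M⁻¹, k = 910 M⁻¹ s⁻¹)

With 40 % of its L left at 5.00 h, the flask should by s have made 0.493 % of right-handed product, and it holds 0.428 %. A neighbouring flask, the same but charged with 4.8 × 10⁻⁴ M of precatalyst, has 26 % of its L left at that time. The same reckoning gives it 0.728 % of right-handed product and eP = 96.1 %. That neighbouring flask holds 0.626 % of right-handed product, with eP = 96.7 %.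

Readings and results are simulated for an exercise; noise was put on by code.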